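C3 of the oxolane ring is a masked symmetry centre. Besides CH3 and OH it holds two two-carbon units, C2–C1' (running to the coumarin 7-oxygen) and C4–C5 (running to the isobutenyl group). Reading both units as vinyl groups leads back to achiral methyl divinyl carbinol 1, the precursor of the key step. One ligand-controlled, hydroxyl-anchored oxygen transfer to a single vinyl group of 1 builds the three-membered ring of 2. The same event fixes the configurations of C2 and C3 and brings in the oxygen that ends as ring O1. Isofraxidin then opens the oxirane at C1', the spare vinyl group is raised to a C5 acetal, and an alkenylboron reagent sets C5.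

Key step: step 1

Atom labels: oxolane O1, C2 (bears C1'H2–OAr), C3 (CH3, OH), C4, C5 (bears C1''H=CMe2). The target is (2S,3R,5R), with the isobutenyl group cis to C3–OH and trans to C2–CH2OAr.

Assumption: the sense of induction of the bishydroxamate catalyst on this carbinol cannot be predicted with certainty. The ligand antipode is therefore fixed by a pilot run correlated with epoxy alcohol of known configuration; both antipodes derive from the commercial trans-cyclohexane-1,2-diamines.

Remark: 1 is a catalogue chemical and is also available in one operation from ethyl acetate and vinylmagnesium bromide.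

Step 1
Reactants: 1 3-methylpenta-1,4-dien-3-ol
Product: 2 (2R)-2-[(2S)-oxiran-2-yl]but-3-en-2-ol
Conditions: Hf(Ot-Bu)4 (10 mol %), enantiopure N,N'-(trans-cyclohexane-1,2-diyl)bis(N-hydroxy-2,2-diarylacetamide) (12 mol %), cumene hydroperoxide (1.3 equiv), MgO, 4 Å MS, toluene, 0 °C, run until 1 is consumed; bulb-to-bulb distillation
Reagents that add atoms: cumene hydroperoxide, CC(C)(OO)c1ccccc1
Why: Alkoxide exchange binds 1 and an η2-cumyl peroxide to the same ligand-wrapped Hf(IV) centre, and the activated peroxide oxygen passes to the neighbouring vinyl π bond in one concerted, suprafacial transfer; the closest known reaction types are the Sharpless desymmetrisation of secondary divinyl carbinols and the group 4 or tungsten bishydroxamate epoxidation of tertiary allylic alcohols, chosen because titanium tartrate turns over poorly with tertiary alkoxides. The oxirane (O, C1', C2) closes by this [2+1] atom transfer, both C–O bonds arising on one alkene face, not by a stepwise displacement. C2 is controlled by the π face that the C2-symmetric ligand leaves open, whereas C3 is controlled by which enantiotopic vinyl group can reach the peroxide while CH3 and the idle vinyl group fill the remaining quadrants, the anti (erythro) O–C2/C3–OH pairing of 2 being the combination sought. The step thus needs coupled group and face selectivity and mono- over bis-oxidation; in the substrate the single hydroxyl secures inner-sphere delivery and the second vinyl group secures error correction. The enantiomer and the C3 epimer of 2 both keep the vinyl group that fits the catalyst and should be oxidised on to polar bis-epoxides, so the purity of 2 should climb with conversion at some cost in mass. The terminal CH2 of the new ring is left as the only unhindered electrophilic site for step 2.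

Step 2
Reactants: 2 (2R)-2-[(2S)-oxiran-2-yl]but-3-en-2-ol; 3 isofraxidin (7-hydroxy-6,8-dimethoxy-2H-chromen-2-one)
Product: 4 7-{[(2S,3R)-2,3-dihydroxy-3-methylpent-4-en-1-yl]oxy}-6,8-dimethoxy-2H-chromen-2-one
Conditions: K2CO3 (0.2 equiv), DMF, 80 °C, sealed tube
Reagents that add atoms: none
Why: Base-catalysed SN2 opening of a terminal epoxide by a phenoxide (Williamson-type etherification) should occur only at unhindered C1', so the C2–O bond and both stereocentres stay untouched, and the weakly basic aryloxide cannot deprotonate the tertiary alcohol enough to start a Payne migration.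

Step 3
Reactants: 4 7-{[(2S,3R)-2,3-dihydroxy-3-methylpent-4-en-1-yl]oxy}-6,8-dimethoxy-2H-chromen-2-one
Product: 5 7-{[(4S,5R)-5-ethenyl-2,2,5-trimethyl-1,3-dioxolan-4-yl]methoxy}-6,8-dimethoxy-2H-chromen-2-one
Conditions: Me2C(OMe)2, PPTS (cat.), CH2Cl2, rt
Reagents that add atoms: 2,2-dimethoxypropane, COC(C)(C)OC
Why: Acid-catalysed transketalisation ties the vicinal C2/C3 diol into a 1,3-dioxolane, which removes both acidic protons before the borane step and shields C2–OH from the later oxidation, and no stereocentre is touched.

Step 4
Reactants: 5 7-{[(4S,5R)-5-ethenyl-2,2,5-trimethyl-1,3-dioxolan-4-yl]methoxy}-6,8-dimethoxy-2H-chromen-2-one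
Product: 7 7-{[(4S,5R)-5-(2-hydroxyethyl)-2,2,5-trimethyl-1,3-dioxolan-4-yl]methoxy}-6,8-dimethoxy-2H-chromen-2-one, via B-alkyl-9-BBN adduct 6 (not isolated)
Conditions: 9-BBN-H (1.5 equiv), THF, 0 °C → rt; then NaBO3·4H2O, THF/H2O, rt
Reagents that add atoms: sodium perborate, [Na+].[Na+].O[B-]1(O)OO[B-](O)(O)OO1 (oxygen of 7); 9-borabicyclo[3.3.1]nonane, B1C2CCCC1CCC2 (its boron and carbons stay only in 6)
Why: In this Brown hydroboration–oxidation the bulky dialkylborane should add anti-Markovnikov to the monosubstituted alkene (boron on C5, away from fully substituted C3) much faster than it attacks the electron-poor pyranone, and perborate replaces boron by oxygen under nearly neutral conditions that spare the lactone.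

Step 5
Reactants: 7 7-{[(4S,5R)-5-(2-hydroxyethyl)-2,2,5-trimethyl-1,3-dioxolan-4-yl]methoxy}-6,8-dimethoxy-2H-chromen-2-one
Product: 8 2-[(4R,5S)-5-{[(6,8-dimethoxy-2-oxo-2H-chromen-7-yl)oxy]methyl}-2,2,4-trimethyl-1,3-dioxolan-4-yl]acetaldehyde
Conditions: TEMPO (10 mol %), PhI(OAc)2, CH2Cl2, rt
Reagents that add atoms: none
Why: Oxoammonium-mediated (TEMPO/diacetoxyiodobenzene) oxidation of a primary alcohol stops at the aldehyde, and its base-free, mildly acidic medium avoids β-elimination of the C3 oxygen.

Step 6
Reactants: 8 2-[(4R,5S)-5-{[(6,8-dimethoxy-2-oxo-2H-chromen-7-yl)oxy]methyl}-2,2,4-trimethyl-1,3-dioxolan-4-yl]acetaldehyde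
Product: 9 7-{[(2S,3R)-3-hydroxy-5-methoxy-3-methyloxolan-2-yl]methoxy}-6,8-dimethoxy-2H-chromen-2-one (both C5 anomers)
Conditions: CSA (10 mol %), MeOH, rt → 40 °C; Et3N quench
Reagents that add atoms: methanol, CO
Why: In this acid-catalysed methanolysis (Fischer-type glycosidation as practised on 2-deoxy sugars) the dioxolane leaves as acetone, the freed C2–OH closes on C5 in a 5-exo-trig sense because C3–OH could only give an oxetane, and methanol caps the lactol, while C2 and C3 are not involved and the anomer mixture is irrelevant since C5 is planarised in step 8.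

Step 7
Reactants: 10 4,4,5,5-tetramethyl-2-(2-methylprop-1-en-1-yl)-1,3,2-dioxaborolane
Product: 11 potassium trifluoro(2-methylprop-1-en-1-yl)borate
Conditions: KHF2 (aq), MeOH, rt; recrystallisation from acetone/Et2O
Reagents that add atoms: potassium hydrogen difluoride, F.[F-].[K+]
Why: The standard KHF2 fluorination of a boronic ester should give the crystalline, air-stable trifluoroborate with the alkene untouched.

Step 8
Reactants: 9 7-{[(2S,3R)-3-hydroxy-5-methoxy-3-methyloxolan-2-yl]methoxy}-6,8-dimethoxy-2H-chromen-2-one; 11 potassium trifluoro(2-methylprop-1-en-1-yl)borate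
Product: 13 7-{[(2S,3R,5R)-3-hydroxy-3-methyl-5-(2-methylprop-1-en-1-yl)oxolan-2-yl]methoxy}-6,8-dimethoxy-2H-chromen-2-one, via oxocarbenium ion 12 (not isolated)
Conditions: 11 (3 equiv), BF3·OEt2 (4 equiv), CH2Cl2, 0 °C; then 9, −78 → −30 °C; cold aq NaHCO3 quench
Reagents that add atoms: none
Why: In this BF3-promoted coupling of a potassium alkenyltrifluoroborate with a cyclic acetal (C-glycosylation type substitution) BF3 strips fluoride from 11 and methoxide from 9, the boron-bearing alkene carbon attacks C5 of 12, and the inside-attack model for five-membered oxocarbenium ions (C3–O pseudoaxial, C3–CH3 pseudoequatorial), possibly reinforced by boron binding to the free C3–OH, should place the new group cis to C3–OH and trans to C2–CH2OAr, that is 5R, in line with the α-selective C-glycosylation of 2-deoxyribofuranosyl donors.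

Compound list
1 | 3-methylpenta-1,4-dien-3-ol | C=CC(C)(O)C=C | starting material
2 | (2R)-2-[(2S)-oxiran-2-yl]but-3-en-2-ol | C=C[C@@](C)(O)[C@@H]1CO1 | intermediate
3 | isofraxidin (7-hydroxy-6,8-dimethoxy-2H-chromen-2-one) | COc1cc2ccc(=O)oc2c(OC)c1O | starting material
4 | 7-{[(2S,3R)-2,3-dihydroxy-3-methylpent-4-en-1-yl]oxy}-6,8-dimethoxy-2H-chromen-2-one | COc1cc2ccc(=O)oc2c(OC)c1OC[C@H](O)[C@](C)(O)C=C | intermediate
5 | 7-{[(4S,5R)-5-ethenyl-2,2,5-trimethyl-1,3-dioxolan-4-yl]methoxy}-6,8-dimethoxy-2H-chromen-2-one | COc1cc2ccc(=O)oc2c(OC)c1OC[C@@H]1OC(C)(C)O[C@]1(C)C=C | intermediate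
6 | B-alkyl-9-BBN adduct of 5, boron on C5 (not isolated) | COc1cc2ccc(=O)oc2c(OC)c1OC[C@@H]1OC(C)(C)O[C@]1(C)CCB1C2CCCC1CCC2 | intermediate
7 | 7-{[(4S,5R)-5-(2-hydroxyethyl)-2,2,5-trimethyl-1,3-dioxolan-4-yl]methoxy}-6,8-dimethoxy-2H-chromen-2-one | COc1cc2ccc(=O)oc2c(OC)c1OC[C@@H]1OC(C)(C)O[C@]1(C)CCO | intermediate
8 | 2-[(4R,5S)-5-{[(6,8-dimethoxy-2-oxo-2H-chromen-7-yl)oxy]methyl}-2,2,4-trimethyl-1,3-dioxolan-4-yl]acetaldehyde | COc1cc2ccc(=O)oc2c(OC)c1OC[C@@H]1OC(C)(C)O[C@]1(C)CC=O | intermediate
9 | 7-{[(2S,3R)-3-hydroxy-5-methoxy-3-methyloxolan-2-yl]methoxy}-6,8-dimethoxy-2H-chromen-2-one, C5 anomers | COc1cc2ccc(=O)oc2c(OC)c1OC[C@@H]1OC(OC)C[C@@]1(C)O | intermediate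
10 | 4,4,5,5-tetramethyl-2-(2-methylprop-1-en-1-yl)-1,3,2-dioxaborolane | CC(C)=CB1OC(C)(C)C(C)(C)O1 | starting material
11 | potassium trifluoro(2-methylprop-1-en-1-yl)borate | [K+].CC(C)=C[B-](F)(F)F | intermediate
12 | (2S,3R)-configured cyclic oxocarbenium ion, O1=C5 (not isolated) | COc1cc2ccc(=O)oc2c(OC)c1OC[C@@H]1[O+]=CC[C@@]1(C)O | intermediate
13 | 7-{[(2S,3R,5R)-3-hydroxy-3-methyl-5-(2-methylprop-1-en-1-yl)oxolan-2-yl]methoxy}-6,8-dimethoxy-2H-chromen-2-one | COc1cc2ccc(=O)oc2c(OC)c1OC[C@@H]1O[C@@H](C=C(C)C)C[C@@]1(C)O | target

Total step count: 8. Longest linear sequence: 7 (steps 1–6 and 8); step 7 is a side branch.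

Steps most likely to fail

Step 1.
- What may go wrong: Oxygen transfer to an unsubstituted vinyl group on a crowded tertiary alkoxide may be slow. The catalyst may also tell CH3 and the idle vinyl group apart only weakly, so group selection (C3) could erode even where face selection (C2) is high. The corrective second oxidation would then consume much material. It does not remove the C2 epimer, which would have to be separated at 4 or 5.
- Fallback: this sets out from 1 and returns at 4. A perrhenate-catalysed 1,3-transposition of the allylic alcohol (Ph3SiOReO3, Et2O, −40 °C) moves the hydroxyl to the chain end and should give the conjugated primary alcohol (E)-3-methylpenta-2,4-dien-1-ol F1, the Z isomer being removed by chromatography. Catalytic Sharpless epoxidation follows (D-(−)-diisopropyl tartrate, Ti(Oi-Pr)4, t-BuOOH, 4 Å MS, CH2Cl2, −20 °C). F1 is a trisubstituted primary allylic alcohol of the geraniol type, the best substrate class of that reaction, and should give [(2R,3R)-3-ethenyl-3-methyloxiran-2-yl]methanol F2. Warming F2 with 3 in aqueous NaOH/t-BuOH sets up the Payne equilibrium with the alkoxide of 2 (inversion at C2, C3–O retained). The phenoxide drains this equilibrium by attack at C1'. Acidification re-closes any opened pyranone and delivers 4.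

Step 8.
- What may go wrong: The alkenylboron reagent may be lost to protodeboronation and the facial bias may be incomplete. The Lewis acid may re-ionise the newly formed allylic C5–O1 bond with loss of configuration. The oxocarbenium ion may lose a proton and then water on the way to a furan.
- Fallback: this sets out from 9 and returns at 13. Allyltrimethylsilane and BF3·OEt2 (CH2Cl2, −78 °C, Hosomi–Sakurai type C-glycosylation) use the nucleophile for which the 1,3-cis preference is best established. They should give 7-{[(2S,3R,5S)-3-hydroxy-3-methyl-5-(prop-2-en-1-yl)oxolan-2-yl]methoxy}-6,8-dimethoxy-2H-chromen-2-one F3, whose C5–O1 bond is not allylic and cannot re-ionise. A one-position alkene migration (Pd–H or Cp*Ru catalyst) should then give 7-{[(2S,3R,5R)-3-hydroxy-3-methyl-5-[(1E)-prop-1-en-1-yl]oxolan-2-yl]methoxy}-6,8-dimethoxy-2H-chromen-2-one F4. Cross-metathesis with excess 2-methylbut-2-ene (Hoveyda–Grubbs II catalyst, CH2Cl2, 40 °C) exchanges ethylidene for isopropylidene under neutral conditions and arrives at 13.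

Step 4.
- What may go wrong: Hydride delivery from the borane to the pyranone carbonyl or its C3=C4 bond may compete with hydroboration of the hindered vinyl group. The lactone may also open during the oxidative work-up.
- Fallback: this sets out from 5 and returns at 8, skipping 6 and 7. It is an aldehyde-selective, nitrite-modified Wacker oxidation (PdCl2(PhCN)2, CuCl2·2H2O, AgNO2, all catalytic, O2, t-BuOH/MeNO2, rt). That reaction is known to favour the terminal carbon for vinyl groups on fully substituted, oxygen-bearing carbons. This fallback makes no new compound (F0).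

Further compounds
F1 | step 1 | (E)-3-methylpenta-2,4-dien-1-ol | C=C/C(C)=C/CO
F2 | step 1 | [(2R,3R)-3-ethenyl-3-methyloxiran-2-yl]methanol | OC[C@H]1O[C@]1(C)C=C
F3 | step 8 | 7-{[(2S,3R,5S)-3-hydroxy-3-methyl-5-(prop-2-en-1-yl)oxolan-2-yl]methoxy}-6,8-dimethoxy-2H-chromen-2-one | COc1cc2ccc(=O)oc2c(OC)c1OC[C@@H]1O[C@@H](CC=C)C[C@@]1(C)O
F4 | step 8 | 7-{[(2S,3R,5R)-3-hydroxy-3-methyl-5-[(1E)-prop-1-en-1-yl]oxolan-2-yl]methoxy}-6,8-dimethoxy-2H-chromen-2-one | COc1cc2ccc(=O)oc2c(OC)c1OC[C@@H]1O[C@@H](/C=C/C)C[C@@]1(C)O
F0 | step 4 | none | none
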